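## The problem

The target **24** is a bicyclo[4.3.1]dec-7-ene: a seven-membered ring (C1–C2–C3–C4–C5–C6–C10) and a cyclohexene (C1–C10–C6–C7–C8–C9) share the one-carbon bridge C10. These core locants, with C11 for the methylidene carbon on C2, are used for every intermediate below. The core carries the C2 methylidene, the enal C7(CHO)=C8, acetates at C4 and C10 and a (2S)-6-methylhept-5-en-2-yl chain at C5. There are six stereocenters, and because a one-carbon bridge can only span cis, C1 and C6 count as one stereochemical unit, the face of the perimeter on which C10 sits. (S)-Citronellal **6** can supply the side-chain centre, C5 (its α-carbon) and C4 (its carbonyl carbon): C5 can be set next to the side-chain centre by catalyst control and C4 by reagent control. C4 and C5 are then the only handles for the bridge face, whereas C10, flanked by two bridgeheads, can be set on its own by hydride addition to a ketone. The enal, the two secondary acetates and the 1,1-disubstituted and trisubstituted alkenes rule out late strong base, strong acid, electrophilic oxidants and hydrogenation, so aldehyde and acetates must come last. The enabling feature is the homoallylic alcohol C10(O)–C6–C7=C8: it is the retron of a carbonyl-ene reaction between a formyl group on C1 and a C6=C7 alkene in the nine-membered perimeter C1–C9, and that cyclononene aldehyde is the oxy-Cope product of a cycloheptanol holding the 1,5-diene C9=C1–C10(OH)–C6–C7=C8.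

## Retrosynthesis

**24 ⇒ 23 ⇒ 22 ⇒ 21 (C–O acyl bonds, oxidation level, silyl ethers).** Both acetates are cut at once and the enal is traced to an allylic primary alcohol, so that one desilylation of **21** frees all three hydroxyls of triol **22**. Acetylating C10 earlier would cost a step and expose an ester to fluoride. The forward steps must oxidise only the allylic alcohol of **22**, then acylate two hindered secondary alcohols of **23**.

**21 ⇒ 20 ⇒ 19 (C10–H bond).** A concerted ene reaction that takes its hydrogen from C8 must place the new hydroxyl over the C7–C9 bridge, which is the 10R epimer **19**, not the 10S configuration of the target. C10 is therefore set by hydride addition to the bridging ketone **20**. This also makes the C10 outcome of the ring closure irrelevant, since either epimer gives **20**. The alternative, displacement with inversion at a carbon between two bridgeheads, would be much less reliable.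

**19 ⇒ 18 ⇒ 17 ⇒ 15 (C6–C10, then C8–C9 with C6–C10 restored).** Cutting C6–C10 gives the cyclononene aldehyde **18**. Its dienolate **17** is the [3,3] product of cycloheptanol **15**, in which C8–C9 is absent and C6–C10 is a ring bond. Cutting C1–C10 instead (the ene reaction in the opposite sense) would require a nine-membered ring with no sigmatropic route from a common ring. Cutting inside the cyclohexene would leave the bridged seven-membered ring and its three centres to be made first. **15** has one ring and four ring stereocenters, two of which (C6, C10) are expendable. The forward step needs a chair transition state, protonation of **17** at C1 and not at C11, and closure on the perimeter face anti to the C4 and C5 substituents.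

**15 ⇒ 14 (C1–C2).** The two exocyclic methylenes are cut between them, giving a vinyl iodide at C1 and an allyl group on C4. Double methylenation of a 1,2-dione or an α-methylene ketone would suffer from enolisation and conjugate addition. A closure at C1–C10 would need a 2-metallated diene that is not readily available. The forward Heck reaction must close a seven-membered ring in the exo mode and eliminate toward C2.

**14 ⇒ 12 ⇒ 11 (C1–C10, C–I).** The 2-iodoallylic alcohol comes from a propargylic alcohol by hydrometallation with internal regiochemistry and iodinolysis. The alkyne comes from an ethynyl nucleophile and aldehyde **11**. C10 need not be controlled.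

**11 ⇒ 9 ⇒ 8 ⇒ 7 (C10=O from C10–N, O–Si, C3–C4).** The C10 aldehyde is masked as a nitromethyl group up to **9**. This lets the C4 aldehyde of **7** react first with an allylboron reagent, which sets C4 by reagent control. The alternative, an aldol construction of C3–C4, would need an unstable β,γ-unsaturated aldehyde partner.

**7 ⇒ 6 + 5 (C5–C6).** A Michael disconnection next to the citronellal carbonyl sets C5 under catalyst control. It also brings in C6 with its complete 2-propenyl substituent and C10 in one step. An aldol/cuprate sequence on a preformed cycloheptenone would reach the same array in roughly twice as many steps.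

**5 ⇒ 2 + 3; 2 ⇒ 1 (C6–C7, O–Si).** The nitrodiene **5** is cut at the bond between the vinyl carbon and the nitrovinyl unit, giving the vinyl bromide **2** (from **1**) and the nitroenamine **3**.

## Roads not taken

**Alternative 1:** Furan (4+3) cycloaddition, cutting C1–C10 and C3–C4. An oxyallyl cation generated at C1–C2–C3 beside a C2 ketone would add across the 2,5-positions of a furan held in the same molecule, giving the oxygen-bridged tricyclic ketone A1.
- Merits: two C–C bonds and both carbocycles form in one step, one ether oxygen becomes both O4 and O10, and the relative configuration of C1, C4 and C10 is locked by the cycloadduct rather than left to a flexible ring. On that last point it is better than the chosen plan.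
- Weak points: the bridge holds O4 and O10 on the same face of the seven-membered ring, whereas **24** has them on opposite faces, so C4 must be inverted after the bridge is opened. The tetrasubstituted C5=C6 alkene of A1 must be reduced with control of two centres, which forces a truncated, saturated side chain whose prenyl terminus is rebuilt later. The C2 ketone must be methylenated and the C7 silyl ether turned into the formyl-bearing C7=C8 unit.
- Comparison: the chosen plan has the methylidene, the C7=C8 alkene and the intact citronellal chain in place when the rings close, and needs about half as many steps afterwards. It pays with a less certain bridge-face selectivity.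

**Alternative 2:** Type 2 intramolecular Diels–Alder reaction, cutting C1–C10 and C8–C9. A 1-silyloxy diene C10=C6–C7=C8 would add to a tethered vinyl ketone C1=C9 to give the bridgehead alkene A2.
- Merits: two C–C bonds and both rings form without anionic intermediates, the tether on the diene 2-position enforces the bridged regiochemistry, and O10 arrives with its configuration fixed by the diene geometry. The chosen plan needs two extra steps (11 and 12) for that.
- Weak points: the alkene of A2 is at C6=C7, not C7=C8. Moving it requires a protonation at C6 with no controlling element and no conjugative driving path. The C2 ketone next to a bridgehead still has to be methylenated, and the silyloxy diene carrying the C5 centre is a sensitive substrate. Facial control by C4 and C5 is no more certain than in the chosen plan.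
- Comparison: in the chosen plan the ene reaction itself places C7=C8 and sets C6–H, and the methylidene is already present.

**Alternative 3:** Amine-catalysed Michael/Michael/aldol cascade from acetaldehyde A4, cutting C1–C9, C6–C10 and C7=C8. The enamine of A4 would add to a nitrodiene at C1, the nitronate carbon C10 would add to a tethered enal at C6 to close the seven-membered ring, and an enamine aldol condensation of C7 onto the C8 aldehyde would close the cyclohexene to give A3.
- Merits: three C–C bonds, both rings, the enal at its final oxidation level and the methylidene all come from one flask. On paper its end game is shorter than that of the chosen plan.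
- Weak points: the seven-membered ring closes by an intramolecular nitro-Michael addition that competes with intermolecular paths and with self-condensation of A4. C6 and C10 are set in a reversible step with uncertain control. The bridging secondary nitro group must then be converted to oxygen by a Nef reaction and a ketone reduction, so the sequence ends with the same C10 reduction as the chosen plan plus a Nef reaction on a hindered centre. The linear substrate is no simpler than **15**.
- Comparison: the chosen plan spreads the risk over separate, individually precedented steps and has oxygen on C10 throughout.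

Key step: step 10

Assumption: C10 in **12**–**16** is drawn as the Felkin–Anh epimer. Its C10 epimer would be carried along unchanged, because C10 is trigonal in **17** and **18**.

## Route

Step 1
Reactants: 1 2-bromoprop-2-en-1-ol
Product: 2 tert-butyl[(2-bromoprop-2-en-1-yl)oxy]diphenylsilane
Conditions: TBDPSCl, imidazole, CH2Cl2, 0 °C to rt
Reagents that add atoms: tert-butyl(chloro)diphenylsilane, CC(C)(C)[Si](Cl)(c1ccccc1)c1ccccc1
Why: Silylation of a primary allylic alcohol with a silyl chloride and imidazole; the bulky diphenyl-tert-butylsilyl group is chosen because it resists silyl migration under the organolithium conditions of step 2 and the potassium alkoxide conditions of step 10.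

Step 2
Reactants: 2 tert-butyl[(2-bromoprop-2-en-1-yl)oxy]diphenylsilane; 3 (E)-N,N-dimethyl-2-nitroethen-1-amine
Product: 5 tert-butyl{[(3E)-2-methylidene-4-nitrobut-3-en-1-yl]oxy}diphenylsilane, via vinyllithium 4 (not isolated)
Conditions: t-BuLi (2 equiv), Et2O, −78 °C; then 3, THF, −78 to −20 °C; 1 M HCl, 0 °C
Reagents that add atoms: none
Why: Bromine–lithium exchange gives 4, which adds to the amine-bearing carbon of the nitroenamine; acid work-up expels dimethylamine (addition–elimination nitrovinylation of an organometallic reagent) and leaves the more stable (E)-nitroalkene.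

Step 3
Reactants: 6 (S)-citronellal; 5 tert-butyl{[(3E)-2-methylidene-4-nitrobut-3-en-1-yl]oxy}diphenylsilane
Product: 7 (2R,3S)-3-{3-[(tert-butyldiphenylsilyl)oxy]prop-1-en-2-yl}-2-[(2S)-6-methylhept-5-en-2-yl]-4-nitrobutanal
Conditions: (S)-2-[diphenyl(trimethylsilyloxy)methyl]pyrrolidine (10 mol%), 4-nitrophenol (10 mol%), toluene, 0 °C to rt
Reagents that add atoms: none
Why: Enamine-mediated asymmetric Michael addition of an aldehyde to a nitroalkene with a diarylprolinol silyl ether: the catalyst shields one face of the (E)-enamine and sets C5 (R) independently of the neighbouring side-chain centre, the synclinal transition state gives the syn adduct (C6 S), and enamines attack 1-nitro-1,3-dienes at the carbon β to nitrogen.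

Step 4
Reactants: 7 (2R,3S)-3-{3-[(tert-butyldiphenylsilyl)oxy]prop-1-en-2-yl}-2-[(2S)-6-methylhept-5-en-2-yl]-4-nitrobutanal
Product: 8 (4S,5R,6S)-6-{3-[(tert-butyldiphenylsilyl)oxy]prop-1-en-2-yl}-5-[(2S)-6-methylhept-5-en-2-yl]-7-nitrohept-1-en-4-ol
Conditions: (−)-Ipc2B(allyl) (Ipc = isopinocampheyl), Et2O, −78 °C; then HOCH2CH2NH2, rt
Reagents that add atoms: (−)-B-allyldiisopinocampheylborane, C=CCB([C@@H]1C[C@@H]2C[C@H]([C@H]1C)C2(C)C)[C@@H]1C[C@@H]2C[C@H]([C@H]1C)C2(C)C
Why: Reagent-controlled asymmetric allylboration through a chair six-membered transition state: the (−)-reagent delivers allyl to the Si face of C4 and gives the 4S alcohol (O4 and the C5 side chain anti in the zigzag chain, cis on the later ring); crude 7 is used so that C5 cannot epimerise, and the non-oxidative work-up spares the nitro group.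

Step 5
Reactants: 8 (4S,5R,6S)-6-{3-[(tert-butyldiphenylsilyl)oxy]prop-1-en-2-yl}-5-[(2S)-6-methylhept-5-en-2-yl]-7-nitrohept-1-en-4-ol
Product: 9 tert-butyl{[(4S,5R,6S)-6-{3-[(tert-butyldiphenylsilyl)oxy]prop-1-en-2-yl}-5-[(2S)-6-methylhept-5-en-2-yl]-7-nitrohept-1-en-4-yl]oxy}dimethylsilane
Conditions: TBSOTf, 2,6-lutidine, CH2Cl2, −78 to 0 °C
Reagents that add atoms: tert-butyldimethylsilyl trifluoromethanesulfonate, CC(C)(C)[Si](C)(C)OS(=O)(=O)C(F)(F)F
Why: Silyl triflate and a hindered pyridine silylate the crowded secondary alcohol; O4 must be masked because both C4 and C10 would otherwise be oxidised in step 11.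

Step 6
Reactants: 9 tert-butyl{[(4S,5R,6S)-6-{3-[(tert-butyldiphenylsilyl)oxy]prop-1-en-2-yl}-5-[(2S)-6-methylhept-5-en-2-yl]-7-nitrohept-1-en-4-yl]oxy}dimethylsilane
Product: 11 (2S,3R,4S)-4-[(tert-butyldimethylsilyl)oxy]-2-{3-[(tert-butyldiphenylsilyl)oxy]prop-1-en-2-yl}-3-[(2S)-6-methylhept-5-en-2-yl]hept-6-enal, via sodium nitronate 10 (not isolated)
Conditions: NaOMe, MeOH, 0 °C; then aq. TiCl3, NH4OAc, THF–H2O, 0 °C to rt
Reagents that add atoms: water, O
Why: Nef reaction in its reductive TiCl3 variant: nitronate 10 is reduced to the imine level and hydrolysed near pH 5, which spares the silyl ethers and all alkenes and avoids enolising the new α-branched β,γ-unsaturated aldehyde.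

Step 7
Reactants: 11 (2S,3R,4S)-4-[(tert-butyldimethylsilyl)oxy]-2-{3-[(tert-butyldiphenylsilyl)oxy]prop-1-en-2-yl}-3-[(2S)-6-methylhept-5-en-2-yl]hept-6-enal
Product: 12 (3S,4S,5R,6S)-6-[(tert-butyldimethylsilyl)oxy]-4-{3-[(tert-butyldiphenylsilyl)oxy]prop-1-en-2-yl}-5-[(2S)-6-methylhept-5-en-2-yl]non-8-en-1-yn-3-ol
Conditions: HC≡CMgBr (3 equiv), THF, −78 to −20 °C; aq. NH4Cl
Reagents that add atoms: ethynylmagnesium bromide, C#C[Mg]Br
Why: 1,2-Addition of an alkynyl Grignard reagent at low temperature, used on crude 11; Felkin–Anh control with the branched C5 carbon as the large group should favour the 10S alcohol, but C10 is erased in step 10, so either epimer serves.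

Step 8
Reactants: 12 (3S,4S,5R,6S)-6-[(tert-butyldimethylsilyl)oxy]-4-{3-[(tert-butyldiphenylsilyl)oxy]prop-1-en-2-yl}-5-[(2S)-6-methylhept-5-en-2-yl]non-8-en-1-yn-3-ol
Product: 14 (3S,4S,5R,6S)-6-[(tert-butyldimethylsilyl)oxy]-4-{3-[(tert-butyldiphenylsilyl)oxy]prop-1-en-2-yl}-2-iodo-5-[(2S)-6-methylhept-5-en-2-yl]nona-1,8-dien-3-ol, via vinylstannane 13 (not isolated)
Conditions: Bu3SnH (1.2 equiv), Mo(CO)3(CNt-Bu)3 (5 mol%), hydroquinone (cat.), THF, 55 °C; then I2, CH2Cl2, −78 to 0 °C
Reagents that add atoms: iodine, II
Why: Isonitrile–molybdenum-catalysed hydrostannation puts tin on the internal carbon of terminal propargylic alcohols and tolerates the free hydroxyl and the alkenes; iododestannylation of 13 is much faster at low temperature than iodination of the other alkenes.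

Step 9
Reactants: 14 (3S,4S,5R,6S)-6-[(tert-butyldimethylsilyl)oxy]-4-{3-[(tert-butyldiphenylsilyl)oxy]prop-1-en-2-yl}-2-iodo-5-[(2S)-6-methylhept-5-en-2-yl]nona-1,8-dien-3-ol
Product: 15 (1S,2S,3R,4S)-4-[(tert-butyldimethylsilyl)oxy]-2-{3-[(tert-butyldiphenylsilyl)oxy]prop-1-en-2-yl}-3-[(2S)-6-methylhept-5-en-2-yl]-6,7-dimethylidenecycloheptan-1-ol
Conditions: Pd(OAc)2 (10 mol%), PPh3 (20 mol%), K2CO3, n-Bu4NCl, DMF (0.005 M), 70 °C
Reagents that add atoms: none
Why: Intramolecular Heck reaction: oxidative addition at C1–I, 7-exo-trig carbopalladation of the allyl alkene (C1–C2 bond) and β-hydride elimination of the only β-hydrogen (on C2) give the 1,2-dimethylidene unit; the other alkenes would need 4-exo, 5-endo or large-ring closures and should not compete.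

Step 10
Reactants: 15 (1S,2S,3R,4S)-4-[(tert-butyldimethylsilyl)oxy]-2-{3-[(tert-butyldiphenylsilyl)oxy]prop-1-en-2-yl}-3-[(2S)-6-methylhept-5-en-2-yl]-6,7-dimethylidenecycloheptan-1-ol
Product: 19 (1R,4S,5R,6R,10R)-4-[(tert-butyldimethylsilyl)oxy]-7-{[(tert-butyldiphenylsilyl)oxy]methyl}-2-methylidene-5-[(2S)-6-methylhept-5-en-2-yl]bicyclo[4.3.1]dec-7-en-10-ol, via potassium alkoxide 16 (not isolated), via potassium dienolate 17 (not isolated), via cyclononene aldehyde 18 (not isolated)
Conditions: KH, 18-crown-6, THF, 0 °C to rt; inverse quench into AcOH–THF, −78 °C; cold aqueous wash; then Me2AlCl, CH2Cl2, −78 to −20 °C (crude 18 not purified)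
Reagents that add atoms: none
Why: Alkoxide 16 undergoes an anionic oxy-Cope shift through a chair in which C5 is axial on the breaking C6–C10 bond and the alkoxide equatorial; this forms C8–C9 and gives the cis-cyclononene dienolate 17, the closest known reaction type being the tandem alkoxide-accelerated oxy-Cope ring expansion and transannular carbonyl-ene reaction of alkenyl cycloalkanols. The nine-membered ring thus arises by two-carbon ring expansion, not by cyclisation. Inverse quench at −78 °C protonates the dienolate kinetically at C1 rather than at C11, giving the β,γ-unsaturated aldehyde 18. Me2AlCl then promotes the transannular ene reaction: C10 bonds to the less substituted alkene carbon C6 while a C8 hydrogen passes to oxygen, and this single bond closes the cyclohexene in the 6-endo mode and the seven-membered ring in the 7-exo mode. C10: the closed six-centre transition state holds the carbonyl oxygen over C8, so the hydroxyl emerges syn to the C7–C9 bridge (10R), which steps 11 and 12 correct. C1 and C6: the bridge can only span cis, so both are fixed together by the perimeter face on which the formyl group lies, and that face is set when C1 is protonated antiperiplanar to the C9–C8 bond in the ring conformer that keeps the C5 side chain pseudo-equatorial on the developing seven-membered ring, leaving only the small silyloxy group axial. The step needs protonation at C1 over C11 (kinetic quench), attack at C6 over C7 (developing positive charge on the fully substituted C7) and hydrogen transfer from C8 and not from the CH2OSi group (only C8–H lies under the oxygen). The bulky primary silyl ether and the hindered secondary one are chosen so that neither migrates to the C10 alkoxide.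

Step 11
Reactants: 19 (1R,4S,5R,6R,10R)-4-[(tert-butyldimethylsilyl)oxy]-7-{[(tert-butyldiphenylsilyl)oxy]methyl}-2-methylidene-5-[(2S)-6-methylhept-5-en-2-yl]bicyclo[4.3.1]dec-7-en-10-ol
Product: 20 (1R,4S,5R,6R)-4-[(tert-butyldimethylsilyl)oxy]-7-{[(tert-butyldiphenylsilyl)oxy]methyl}-2-methylidene-5-[(2S)-6-methylhept-5-en-2-yl]bicyclo[4.3.1]dec-7-en-10-one
Conditions: Dess–Martin periodinane, pyridine, CH2Cl2, 0 °C to rt
Reagents that add atoms: none
Why: Dess–Martin oxidation of a hindered secondary alcohol under buffered conditions; both α-carbons are bridgeheads, so they cannot epimerise and the β,γ-alkenes cannot move into conjugation without forming a twisted bridgehead enone.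

Step 12
Reactants: 20 (1R,4S,5R,6R)-4-[(tert-butyldimethylsilyl)oxy]-7-{[(tert-butyldiphenylsilyl)oxy]methyl}-2-methylidene-5-[(2S)-6-methylhept-5-en-2-yl]bicyclo[4.3.1]dec-7-en-10-one
Product: 21 (1R,4S,5R,6R,10S)-4-[(tert-butyldimethylsilyl)oxy]-7-{[(tert-butyldiphenylsilyl)oxy]methyl}-2-methylidene-5-[(2S)-6-methylhept-5-en-2-yl]bicyclo[4.3.1]dec-7-en-10-ol
Conditions: NaBH4, MeOH–CH2Cl2, −40 to 0 °C
Reagents that add atoms: none
Why: Steric approach control in hydride addition to a bridging ketone: the face over the cyclohexene bridge (sp2 carbons C7 and C8, one pseudo-axial hydrogen on C9) is more open than the face over the four-carbon bridge (inward hydrogens on C3 and C5), so hydride should enter syn to C7–C9 and leave the hydroxyl over the seven-membered ring (10S).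

Step 13
Reactants: 21 (1R,4S,5R,6R,10S)-4-[(tert-butyldimethylsilyl)oxy]-7-{[(tert-butyldiphenylsilyl)oxy]methyl}-2-methylidene-5-[(2S)-6-methylhept-5-en-2-yl]bicyclo[4.3.1]dec-7-en-10-ol
Product: 22 (1R,4S,5R,6R,10S)-7-(hydroxymethyl)-2-methylidene-5-[(2S)-6-methylhept-5-en-2-yl]bicyclo[4.3.1]dec-7-ene-4,10-diol
Conditions: n-Bu4NF, THF, rt to 40 °C
Reagents that add atoms: none
Why: Fluoride cleaves both silyl ethers in one operation; no base-sensitive group is present at this stage.

Step 14
Reactants: 22 (1R,4S,5R,6R,10S)-7-(hydroxymethyl)-2-methylidene-5-[(2S)-6-methylhept-5-en-2-yl]bicyclo[4.3.1]dec-7-ene-4,10-diol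
Product: 23 (1R,4S,5R,6R,10S)-4,10-dihydroxy-2-methylidene-5-[(2S)-6-methylhept-5-en-2-yl]bicyclo[4.3.1]dec-7-ene-7-carbaldehyde
Conditions: MnO2, CH2Cl2, rt
Reagents that add atoms: none
Why: MnO2 oxidises only the allylic primary alcohol; the C4 and C10 hydroxyls are homoallylic secondary alcohols and are left alone.

Step 15
Reactants: 23 (1R,4S,5R,6R,10S)-4,10-dihydroxy-2-methylidene-5-[(2S)-6-methylhept-5-en-2-yl]bicyclo[4.3.1]dec-7-ene-7-carbaldehyde
Product: 24 (1R,4S,5R,6R,10S)-7-formyl-2-methylidene-5-[(2S)-6-methylhept-5-en-2-yl]bicyclo[4.3.1]dec-7-ene-4,10-diyl diacetate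
Conditions: Ac2O, pyridine, DMAP (cat.), CH2Cl2, rt
Reagents that add atoms: acetic anhydride, CC(=O)OC(C)=O
Why: DMAP-catalysed acylation esterifies both hindered secondary alcohols under conditions that leave the enal and all stereocenters untouched.

## Compound list

1 | 2-bromoprop-2-en-1-ol | OCC(Br)=C | starting material
2 | tert-butyl[(2-bromoprop-2-en-1-yl)oxy]diphenylsilane | C=C(Br)CO[Si](c1ccccc1)(c1ccccc1)C(C)(C)C | intermediate
3 | (E)-N,N-dimethyl-2-nitroethen-1-amine | CN(C)/C=C/[N+](=O)[O-] | starting material
4 | {3-[(tert-butyldiphenylsilyl)oxy]prop-1-en-2-yl}lithium | [Li]C(=C)CO[Si](c1ccccc1)(c1ccccc1)C(C)(C)C | intermediate (not isolated)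
5 | tert-butyl{[(3E)-2-methylidene-4-nitrobut-3-en-1-yl]oxy}diphenylsilane | [O-][N+](=O)/C=C/C(=C)CO[Si](c1ccccc1)(c1ccccc1)C(C)(C)C | intermediate
6 | (S)-citronellal, (3S)-3,7-dimethyloct-6-enal | O=CC[C@@H](C)CCC=C(C)C | starting material
7 | (2R,3S)-3-{3-[(tert-butyldiphenylsilyl)oxy]prop-1-en-2-yl}-2-[(2S)-6-methylhept-5-en-2-yl]-4-nitrobutanal | O=C[C@H]([C@@H](C)CCC=C(C)C)[C@H](C[N+](=O)[O-])C(=C)CO[Si](c1ccccc1)(c1ccccc1)C(C)(C)C | intermediate
8 | (4S,5R,6S)-6-{3-[(tert-butyldiphenylsilyl)oxy]prop-1-en-2-yl}-5-[(2S)-6-methylhept-5-en-2-yl]-7-nitrohept-1-en-4-ol | C=CC[C@H](O)[C@H]([C@@H](C)CCC=C(C)C)[C@H](C[N+](=O)[O-])C(=C)CO[Si](c1ccccc1)(c1ccccc1)C(C)(C)C | intermediate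
9 | tert-butyl{[(4S,5R,6S)-6-{3-[(tert-butyldiphenylsilyl)oxy]prop-1-en-2-yl}-5-[(2S)-6-methylhept-5-en-2-yl]-7-nitrohept-1-en-4-yl]oxy}dimethylsilane | C=CC[C@H](O[Si](C)(C)C(C)(C)C)[C@H]([C@@H](C)CCC=C(C)C)[C@H](C[N+](=O)[O-])C(=C)CO[Si](c1ccccc1)(c1ccccc1)C(C)(C)C | intermediate
10 | sodium nitronate of 9 | [Na+].C=CC[C@H](O[Si](C)(C)C(C)(C)C)[C@H]([C@@H](C)CCC=C(C)C)[C@H](C=[N+]([O-])[O-])C(=C)CO[Si](c1ccccc1)(c1ccccc1)C(C)(C)C | intermediate (not isolated)
11 | (2S,3R,4S)-4-[(tert-butyldimethylsilyl)oxy]-2-{3-[(tert-butyldiphenylsilyl)oxy]prop-1-en-2-yl}-3-[(2S)-6-methylhept-5-en-2-yl]hept-6-enal | C=CC[C@H](O[Si](C)(C)C(C)(C)C)[C@H]([C@@H](C)CCC=C(C)C)[C@H](C=O)C(=C)CO[Si](c1ccccc1)(c1ccccc1)C(C)(C)C | intermediate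
12 | (3S,4S,5R,6S)-6-[(tert-butyldimethylsilyl)oxy]-4-{3-[(tert-butyldiphenylsilyl)oxy]prop-1-en-2-yl}-5-[(2S)-6-methylhept-5-en-2-yl]non-8-en-1-yn-3-ol | C=CC[C@H](O[Si](C)(C)C(C)(C)C)[C@H]([C@@H](C)CCC=C(C)C)[C@H]([C@H](O)C#C)C(=C)CO[Si](c1ccccc1)(c1ccccc1)C(C)(C)C | intermediate
13 | (3S,4S,5R,6S)-6-[(tert-butyldimethylsilyl)oxy]-4-{3-[(tert-butyldiphenylsilyl)oxy]prop-1-en-2-yl}-5-[(2S)-6-methylhept-5-en-2-yl]-2-(tributylstannyl)nona-1,8-dien-3-ol | C=CC[C@H](O[Si](C)(C)C(C)(C)C)[C@H]([C@@H](C)CCC=C(C)C)[C@H]([C@H](O)C(=C)[Sn](CCCC)(CCCC)CCCC)C(=C)CO[Si](c1ccccc1)(c1ccccc1)C(C)(C)C | intermediate (not isolated)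
14 | (3S,4S,5R,6S)-6-[(tert-butyldimethylsilyl)oxy]-4-{3-[(tert-butyldiphenylsilyl)oxy]prop-1-en-2-yl}-2-iodo-5-[(2S)-6-methylhept-5-en-2-yl]nona-1,8-dien-3-ol | C=CC[C@H](O[Si](C)(C)C(C)(C)C)[C@H]([C@@H](C)CCC=C(C)C)[C@H]([C@H](O)C(I)=C)C(=C)CO[Si](c1ccccc1)(c1ccccc1)C(C)(C)C | intermediate
15 | (1S,2S,3R,4S)-4-[(tert-butyldimethylsilyl)oxy]-2-{3-[(tert-butyldiphenylsilyl)oxy]prop-1-en-2-yl}-3-[(2S)-6-methylhept-5-en-2-yl]-6,7-dimethylidenecycloheptan-1-ol | C=C1C[C@H](O[Si](C)(C)C(C)(C)C)[C@H]([C@@H](C)CCC=C(C)C)[C@@H](C(=C)CO[Si](c2ccccc2)(c2ccccc2)C(C)(C)C)[C@H](O)C1=C | intermediate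
16 | potassium alkoxide of 15 | C=C1C[C@H](O[Si](C)(C)C(C)(C)C)[C@H]([C@@H](C)CCC=C(C)C)[C@@H](C(=C)CO[Si](c2ccccc2)(c2ccccc2)C(C)(C)C)[C@H]([O-])C1=C.[K+] | intermediate (not isolated)
17 | potassium (Z)-dienolate of cyclononene aldehyde 18 (C5 and C8 cis on C6=C7) | [K+].[O-]/C=C1\C(=C)C[C@H](O[Si](C)(C)C(C)(C)C)[C@H]([C@@H](C)CCC=C(C)C)/C=C(CO[Si](c2ccccc2)(c2ccccc2)C(C)(C)C)\CC1 | intermediate (not isolated)
18 | (1R,4E,6R,7S)-7-[(tert-butyldimethylsilyl)oxy]-4-{[(tert-butyldiphenylsilyl)oxy]methyl}-6-[(2S)-6-methylhept-5-en-2-yl]-9-methylidenecyclonon-4-ene-1-carbaldehyde | O=C[C@H]1C(=C)C[C@H](O[Si](C)(C)C(C)(C)C)[C@H]([C@@H](C)CCC=C(C)C)/C=C(CO[Si](c2ccccc2)(c2ccccc2)C(C)(C)C)\CC1 | intermediate (not isolated)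
19 | (1R,4S,5R,6R,10R)-4-[(tert-butyldimethylsilyl)oxy]-7-{[(tert-butyldiphenylsilyl)oxy]methyl}-2-methylidene-5-[(2S)-6-methylhept-5-en-2-yl]bicyclo[4.3.1]dec-7-en-10-ol | C=C1C[C@H](O[Si](C)(C)C(C)(C)C)[C@H]([C@@H](C)CCC=C(C)C)[C@@H]2C(CO[Si](c3ccccc3)(c3ccccc3)C(C)(C)C)=CC[C@H]1[C@H]2O | intermediate
20 | (1R,4S,5R,6R)-4-[(tert-butyldimethylsilyl)oxy]-7-{[(tert-butyldiphenylsilyl)oxy]methyl}-2-methylidene-5-[(2S)-6-methylhept-5-en-2-yl]bicyclo[4.3.1]dec-7-en-10-one | C=C1C[C@H](O[Si](C)(C)C(C)(C)C)[C@H]([C@@H](C)CCC=C(C)C)[C@@H]2C(CO[Si](c3ccccc3)(c3ccccc3)C(C)(C)C)=CC[C@H]1C2=O | intermediate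
21 | (1R,4S,5R,6R,10S)-4-[(tert-butyldimethylsilyl)oxy]-7-{[(tert-butyldiphenylsilyl)oxy]methyl}-2-methylidene-5-[(2S)-6-methylhept-5-en-2-yl]bicyclo[4.3.1]dec-7-en-10-ol | C=C1C[C@H](O[Si](C)(C)C(C)(C)C)[C@H]([C@@H](C)CCC=C(C)C)[C@@H]2C(CO[Si](c3ccccc3)(c3ccccc3)C(C)(C)C)=CC[C@H]1[C@@H]2O | intermediate
22 | (1R,4S,5R,6R,10S)-7-(hydroxymethyl)-2-methylidene-5-[(2S)-6-methylhept-5-en-2-yl]bicyclo[4.3.1]dec-7-ene-4,10-diol | C=C1C[C@H](O)[C@H]([C@@H](C)CCC=C(C)C)[C@@H]2C(CO)=CC[C@H]1[C@@H]2O | intermediate
23 | (1R,4S,5R,6R,10S)-4,10-dihydroxy-2-methylidene-5-[(2S)-6-methylhept-5-en-2-yl]bicyclo[4.3.1]dec-7-ene-7-carbaldehyde | C=C1C[C@H](O)[C@H]([C@@H](C)CCC=C(C)C)[C@@H]2C(C=O)=CC[C@H]1[C@@H]2O | intermediate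
24 | (1R,4S,5R,6R,10S)-7-formyl-2-methylidene-5-[(2S)-6-methylhept-5-en-2-yl]bicyclo[4.3.1]dec-7-ene-4,10-diyl diacetate (CNP0197379.1) | C=C1C[C@H](OC(C)=O)[C@H]([C@@H](C)CCC=C(C)C)[C@@H]2C(C=O)=CC[C@H]1[C@@H]2OC(C)=O | target

## Step count and least certain steps

Total: 15 steps. Longest linear sequence: 15 steps (**1** to **24**); 13 steps from (S)-citronellal **6**.

**Step 10 (key step).** The most likely failure is poor facial selectivity when dienolate **17** is protonated at C1. The formyl group would then lie on the perimeter face syn to the C4 and C5 substituents and the bridge would close on the wrong face. The preference rests only on the conformation of a flexible nine-membered ring. Some protonation at C11, moving the exocyclic alkene into conjugation, would also remove material.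
Fallback, from **15** back to **19**: the two events are separated. After the oxy-Cope shift, **17** is trapped with chlorotrimethylsilane and the trimethylsilyl dienol ether of the cyclononene aldehyde F1 is isolated. F1 is cleaved with methyllithium to the lithium dienolate, which has a different counter-ion and aggregation state. This is protonated at −100 °C with a hindered phenol to give **18**, which is closed with Me2AlCl to **19**. Any unwanted C1 epimer of **18** that does not cyclise is resilylated to F1 and recycled.

**Step 9.** The 7-exo carbopalladation may be slow. Reduction of the C–I bond, palladium hydride-mediated migration of the new exocyclic double bonds into the ring, or intermolecular coupling could then take over.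
Fallback, from **7** back to **15**: the C1–C2 bond is made by an sp2–sp2 coupling whose site is fixed in advance.
- **7** is treated with a chiral B-(2-bromoallyl)-1,3,2-diazaborolidine, made from the bis(p-toluenesulfonamide) of 1,2-diphenylethane-1,2-diamine, BBr3 and tributyl(2-bromoallyl)stannane in the enantiomeric series that attacks the Si face. This gives the 2-bromoallyl carbinol F2.
- Silylation as in step 5 gives the silyl ether F3, the Nef reaction of step 6 gives the aldehyde F4, and ethynylmagnesium bromide gives the propargylic alcohol F5.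
- Molybdenum-catalysed hydrostannation as in step 8, without iodine, gives the α-vinylstannane F6.
- An intramolecular Stille coupling (Pd(PPh3)4, CuI, CsF, DMF) closes the ring to **15**.

**Step 6.** The reduction may stall at the oxime stage. Alternatively, the isopropenyl-type double bond may migrate into conjugation with the new aldehyde under conditions that are too basic or too acidic.
Fallback, from **9** back to **11**: the nitro group is reduced deliberately to the oxime F7 with SnCl2, thiophenol and triethylamine. The oxime is then exchanged onto glyoxylic acid in buffered aqueous THF, which releases **11** under nearly neutral conditions.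

**Step 12.** Hydride may be delivered from the seven-membered-ring side, which would return the 10R alcohol **19**. The steric difference between the two faces of a bridging ketone is modest.
Fallback, from **20** back to **22**: both silyl ethers are removed first with n-Bu4NF to give the keto diol F8. The ketone is then reduced with Me4NBH(OAc)3. The reagent is bound by the C7 hydroxymethyl group and delivers hydride intramolecularly from the cyclohexene face, giving triol **22** directly.

**Step 2.** Vinyllithium **4** may undergo oxygen-to-carbon silyl migration, or the product nitrodiene may be consumed by a second addition under the basic conditions.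
Fallback, from **2** back to **5**: **4** is quenched with N,N-dimethylformamide to give the 2-(silyloxymethyl)acrolein F9. A base-catalysed Henry reaction with nitromethane at low temperature gives the racemic nitro alcohol F10. Dehydration with methanesulfonyl chloride and triethylamine gives **5**.

## Further compounds

F1 | step 10 | trimethylsilyl dienol ether of cyclononene aldehyde 18 | C[Si](C)(C)O/C=C1\C(=C)C[C@H](O[Si](C)(C)C(C)(C)C)[C@H]([C@@H](C)CCC=C(C)C)/C=C(CO[Si](c2ccccc2)(c2ccccc2)C(C)(C)C)\CC1
F2 | step 9 | (4S,5R,6S)-2-bromo-6-{3-[(tert-butyldiphenylsilyl)oxy]prop-1-en-2-yl}-5-[(2S)-6-methylhept-5-en-2-yl]-7-nitrohept-1-en-4-ol | C=C(Br)C[C@H](O)[C@H]([C@@H](C)CCC=C(C)C)[C@H](C[N+](=O)[O-])C(=C)CO[Si](c1ccccc1)(c1ccccc1)C(C)(C)C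
F3 | step 9 | 4-O-tert-butyldimethylsilyl ether of F2 | C=C(Br)C[C@H](O[Si](C)(C)C(C)(C)C)[C@H]([C@@H](C)CCC=C(C)C)[C@H](C[N+](=O)[O-])C(=C)CO[Si](c1ccccc1)(c1ccccc1)C(C)(C)C
F4 | step 9 | (2S,3R,4S)-6-bromo-4-[(tert-butyldimethylsilyl)oxy]-2-{3-[(tert-butyldiphenylsilyl)oxy]prop-1-en-2-yl}-3-[(2S)-6-methylhept-5-en-2-yl]hept-6-enal | C=C(Br)C[C@H](O[Si](C)(C)C(C)(C)C)[C@H]([C@@H](C)CCC=C(C)C)[C@H](C=O)C(=C)CO[Si](c1ccccc1)(c1ccccc1)C(C)(C)C
F5 | step 9 | (3S,4S,5R,6S)-8-bromo-6-[(tert-butyldimethylsilyl)oxy]-4-{3-[(tert-butyldiphenylsilyl)oxy]prop-1-en-2-yl}-5-[(2S)-6-methylhept-5-en-2-yl]non-8-en-1-yn-3-ol | C=C(Br)C[C@H](O[Si](C)(C)C(C)(C)C)[C@H]([C@@H](C)CCC=C(C)C)[C@H]([C@H](O)C#C)C(=C)CO[Si](c1ccccc1)(c1ccccc1)C(C)(C)C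
F6 | step 9 | (3S,4S,5R,6S)-8-bromo-6-[(tert-butyldimethylsilyl)oxy]-4-{3-[(tert-butyldiphenylsilyl)oxy]prop-1-en-2-yl}-5-[(2S)-6-methylhept-5-en-2-yl]-2-(tributylstannyl)nona-1,8-dien-3-ol | C=C(Br)C[C@H](O[Si](C)(C)C(C)(C)C)[C@H]([C@@H](C)CCC=C(C)C)[C@H]([C@H](O)C(=C)[Sn](CCCC)(CCCC)CCCC)C(=C)CO[Si](c1ccccc1)(c1ccccc1)C(C)(C)C
F7 | step 6 | oxime of aldehyde 11 (mixture of oxime geometries) | C=CC[C@H](O[Si](C)(C)C(C)(C)C)[C@H]([C@@H](C)CCC=C(C)C)[C@H](C=NO)C(=C)CO[Si](c1ccccc1)(c1ccccc1)C(C)(C)C
F8 | step 12 | (1R,4S,5R,6R)-4-hydroxy-7-(hydroxymethyl)-2-methylidene-5-[(2S)-6-methylhept-5-en-2-yl]bicyclo[4.3.1]dec-7-en-10-one | C=C1C[C@H](O)[C@H]([C@@H](C)CCC=C(C)C)[C@@H]2C(CO)=CC[C@H]1C2=O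
F9 | step 2 | 2-{[(tert-butyldiphenylsilyl)oxy]methyl}prop-2-enal | C=C(C=O)CO[Si](c1ccccc1)(c1ccccc1)C(C)(C)C
F10 | step 2 | 3-{[(tert-butyldiphenylsilyl)oxy]methyl}-1-nitrobut-3-en-2-ol (racemic) | C=C(CO[Si](c1ccccc1)(c1ccccc1)C(C)(C)C)C(O)C[N+](=O)[O-]
A1 | alternative 1 | oxygen-bridged tricyclic ketone (C4–O–C10 ether bridge, C2 ketone, C5=C6 alkene, C7 triisopropylsilyl ether, silyloxypentyl side chain) | O=C1C[C@@H]3C([C@@H](C)CCCO[Si](C)(C)C(C)(C)C)=C2[C@H](O[Si](C(C)C)(C(C)C)C(C)C)CC[C@H]1[C@@H]2O3
A2 | alternative 2 | bicyclo[4.3.1]dec-6-en-2-one cycloadduct (bridgehead C6=C7 alkene, C4 and C10 tert-butyldimethylsilyl ethers, C7 (4-methoxybenzyloxy)methyl group) | O=C1C[C@H](O[Si](C)(C)C(C)(C)C)[C@H]([C@@H](C)CCC=C(C)C)C2=C(COCc3ccc(OC)cc3)CC[C@H]1[C@@H]2O[Si](C)(C)C(C)(C)C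
A3 | alternative 3 | 4-[(tert-butyldimethylsilyl)oxy]-2-methylidene-10-nitrobicyclo[4.3.1]dec-7-ene-7-carbaldehyde bearing the C5 side chain | C=C1C[C@H](O[Si](C)(C)C(C)(C)C)[C@H]([C@@H](C)CCC=C(C)C)[C@@H]2C(C=O)=CC[C@H]1[C@@H]2[N+](=O)[O-]
A4 | alternative 3 | acetaldehyde | CC=O
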